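**Plan**

- **Retrosynthetic cuts, in order:** the C3–O acyl bond (angelate), the C11–O aryl ether bond (umbelliferone), the C8–O and C9–C11 bonds on ring B, the C3–C4 bond of ring A, and last the C10–C1 and C10–CH3 bonds.
- **Enabling feature:** ring B with C5, the methyl-bearing C8 and C9 is the carvone ring, and the gem-dimethyl carbon C4 on C5 is its isopropenyl carbon. Adding H• to the =CH2 end creates the second C4 methyl and a tertiary C4 radical placed 1,6 to an aldehyde at C3.
- **Forward order:** ring B comes with (R)-carvone. Two α′-alkylations (methyl, then propargyl as a masked 3-oxopropyl chain C1–C3) build C10. Ring A closes by radical C3–C4 bond formation. C11, the C8 carbinol, the coumarin and the angelate follow without protecting groups.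
- **Stereochemistry:** C5 comes from carvone and C10 from alkylation anti to the isopropenyl group. C9 and C8 come from α-face hydroboration and epoxidation opposite the axial C10 methyl. C3 comes from equatorial hydride delivery to the 3-ketone.

Key step: step 4

Assumption: drimane numbering is used for all bicyclic compounds (decalin C1–C10, C11 on C9, C12 on C8), and the alcohol from the ring closure and the dienol made from it are drawn as the equatorial 3β-epimers, although the 3α-epimers may accompany them; both are carried on together because C3 is reset later.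

Step 1
Reactants: 1 (R)-(−)-carvone
Product: 3 (5R,6S)-6-methylcarvone, via lithium dienolate 2 (not isolated)
Conditions: LiN(i-Pr)2, THF, −78 °C; MeI, −78 → 0 °C
Reagents that add atoms: iodomethane, CI
Why: Kinetic α′-deprotonation of the cross-conjugated enone followed by SN2 enolate methylation; the new centre should form mainly trans to the isopropenyl group, but it is flattened again in step 2, so the epimer content does not matter.

Step 2
Reactants: 3 (5R,6S)-6-methylcarvone; 4 propargyl bromide
Product: 6 (5S,6S)-2,6-dimethyl-5-(prop-1-en-2-yl)-6-(prop-2-yn-1-yl)cyclohex-2-en-1-one, via lithium enolate 5 (not isolated)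
Conditions: LiN(i-Pr)2, THF, −78 → 0 °C; then 4, −78 °C → rt
Reagents that add atoms: none
Why: Enolate alkylation with a propargylic halide, which is reactive enough for a tetrasubstituted enolate; the electrophile enters anti to the neighbouring isopropenyl group, so the three-carbon chain ends up trans and the methyl cis to it, which fixes the quaternary centre C10.

Step 3
Reactants: 6 (5S,6S)-2,6-dimethyl-5-(prop-1-en-2-yl)-6-(prop-2-yn-1-yl)cyclohex-2-en-1-one
Product: 8 3-[(1S,6S)-1,3-dimethyl-2-oxo-6-(prop-1-en-2-yl)cyclohex-3-en-1-yl]propanal, via alkenyldicyclohexylborane 7 (not isolated)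
Conditions: Cy2BH (from BH3·SMe2, cyclohexene), THF, 0 °C; then 30% H2O2, aq. NaH2PO4/Na2HPO4 (pH 7), 0 °C → rt
Reagents that add atoms: hydrogen peroxide, OO
Why: Anti-Markovnikov hydroboration–oxidation of a terminal alkyne; the bulky dialkylborane should add to the alkyne much faster than to the 1,1-disubstituted alkene or the hindered enone, and buffered oxidation of the alkenylborane gives the enol and hence the aldehyde without nucleophilic epoxidation of the enone, no stereocentre being touched.

Step 4
Reactants: 8 3-[(1S,6S)-1,3-dimethyl-2-oxo-6-(prop-1-en-2-yl)cyclohex-3-en-1-yl]propanal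
Product: 9 3β-hydroxy-11-nordrim-7-en-9-one
Conditions: Fe(acac)3 (30 mol %), PhSiH3 (slow addition), degassed EtOH (0.02 M), 60 °C
Reagents that add atoms: none
Why: An iron hydride formed from Fe(acac)3 and PhSiH3 transfers H• to the CH2 terminus of the isopropenyl group, which creates the second C4 methyl and a tertiary C4 radical; this radical adds to the aldehyde carbon C3, and the alkoxy radical is reduced by divalent iron and protonated by ethanol, which regenerates trivalent iron. The closest known reactions are the iron-hydride reductive cyclisation of alkene-tethered ketones and the intermolecular iron-hydride coupling of unactivated alkenes with aldehydes. Ring A closes 6-exo-trig (C4 onto C3, oxygen exocyclic) through a chair in which the C5–C4 and C10–C1 bonds are trans-diequatorial on ring B, so only the trans-decalin can form. C3 is the only new stereocentre and is governed merely by the preference of the C=O group for the pseudo-equatorial position of that chair, so the equatorial 3β-alcohol should prevail over its 3α-epimer; the outcome is not relied on, because C3 is reset in steps 6 and 7. The step needs hydrogen-atom transfer to the isopropenyl group and not to the enone, which the unhindered, electron-rich =CH2 terminus secures against the internal, electron-poor C7, and the C4 radical cannot reach the enone β-carbon C7 without forming a four-membered ring. Because addition to C=O is reversible, high dilution, slow silane addition and the protic solvent are used so that trapping of the alkoxy radical outruns β-scission and premature reduction of the C4 radical.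

Step 5
Reactants: 9 3β-hydroxy-11-nordrim-7-en-9-one
Product: 10 drima-7,9(11)-dien-3β-ol
Conditions: Cp2TiMe2 (3.5 equiv), toluene, 75 °C, dark
Reagents that add atoms: dimethyltitanocene, C[Ti+2]C.c1cc[cH-]c1.c1cc[cH-]c1
Why: Petasis methylenation; the non-basic Cp2Ti=CH2 released on heating undergoes [2+2] addition and cycloreversion with the C9 carbonyl and copes with neopentyl-type ketones that resist Wittig reagents, while the free hydroxyl only takes up extra reagent as a titanium alkoxide that is hydrolysed on work-up, and no stereocentre forms.

Step 6
Reactants: 10 drima-7,9(11)-dien-3β-ol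
Product: 11 drima-7,9(11)-dien-3-one
Conditions: Dess–Martin periodinane, CH2Cl2, 0 °C → rt
Reagents that add atoms: none
Why: Dess–Martin oxidation of the hindered secondary alcohol under nearly neutral conditions should leave the exocyclic diene alone and merges both C3 epimers into a single ketone.

Step 7
Reactants: 11 drima-7,9(11)-dien-3-one
Product: 12 drima-7,9(11)-dien-3α-ol
Conditions: LiBH(s-Bu)3, THF, −78 °C; then H2O
Reagents that add atoms: none
Why: Diastereoselective ketone reduction with a bulky trialkylborohydride; the reagent approaches the 4,4-dimethyl-3-ketone along the equatorial trajectory, away from the axial hydrogens on C1 and C5, and should give the axial 3α-alcohol as it does with 4,4-dimethyl-3-oxo steroids and triterpenes, the diene being inert to hydride.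

Step 8
Reactants: 12 drima-7,9(11)-dien-3α-ol
Product: 14 drim-7-ene-3α,11-diol, via B-alkyl-9-BBN adduct 13 (not isolated)
Conditions: 9-BBN (3 equiv), THF, 60 °C; then NaOH, 30% H2O2, 0 °C → rt
Reagents that add atoms: hydrogen peroxide, OO
Why: Brown hydroboration–oxidation; 9-BBN selects the terminal 1,1-disubstituted C9=C11 bond over the trisubstituted C7=C8 bond, places boron on C11 and delivers hydrogen to C9 from the α face opposite the axial C10 methyl, which sets 9α-H and a β-equatorial CH2OH group.

Step 9
Reactants: 14 drim-7-ene-3α,11-diol
Product: 15 7α,8α-epoxydrimane-3α,11-diol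
Conditions: mCPBA, CH2Cl2, 0 °C
Reagents that add atoms: 3-chloroperbenzoic acid, OOC(=O)c1cccc(Cl)c1
Why: Prilezhaev epoxidation of the only remaining alkene; the peracid should come from the α face, because the axial C10 methyl and the C9 side chain screen the β face, which sets the C8–O (and C7–O) bond α and leaves the C8 methyl β.

Step 10
Reactants: 15 7α,8α-epoxydrimane-3α,11-diol
Product: 16 drimane-3α,8α,11-triol
Conditions: LiBHEt3 (6 equiv), THF, 65 °C; then H2O
Reagents that add atoms: none
Why: SN2 hydride opening of a trisubstituted epoxide; the strongly nucleophilic and bulky LiBHEt3 should attack the secondary C7 rather than the tertiary C8, whose rear side lies under the C10 methyl, so the C8–O bond is kept and C8 emerges as the 8α-carbinol with an 8β-methyl, although this opening runs against the trans-diaxial (Fürst–Plattner) preference and therefore needs heat.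

Step 11
Reactants: 16 drimane-3α,8α,11-triol; 17 umbelliferone
Product: 18 7-[(3α,8α-dihydroxydriman-11-yl)oxy]coumarin
Conditions: PPh3, DIAD, THF, 0 → 40 °C
Reagents that add atoms: none
Why: Mitsunobu etherification; only the primary C11 hydroxyl can give a displaceable oxyphosphonium ion, since the axial C3 hydroxyl next to the gem-dimethyl carbon and the tertiary C8 hydroxyl are too hindered, and the acidic phenol is a good pronucleophile, no stereocentre being involved.

Step 12
Reactants: 18 7-[(3α,8α-dihydroxydriman-11-yl)oxy]coumarin; 19 angelic acid
Product: 21 3α-angeloyloxy-8α-hydroxy-11-(2-oxo-2H-chromen-7-yloxy)drimane (CNP0189964.4), via mixed anhydride 20 (not isolated)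
Conditions: 19, 2,4,6-trichlorobenzoyl chloride, Et3N, toluene, rt; then 18, 80 °C
Reagents that add atoms: none
Why: Yamaguchi-type mixed-anhydride esterification run without a nucleophilic catalyst, the established way to make angelates without Z to E isomerisation to the tiglate; the secondary 3α-hydroxyl should be acylated while the tertiary 8α-hydroxyl stays free, and C3 keeps its configuration because its C–O bond is not broken.

**Compound list**

1 | (R)-(−)-carvone | CC1=CC[C@@H](C(C)=C)CC1=O | starting material
2 | lithium cross-conjugated dienolate of carvone | CC1=CC[C@@H](C(C)=C)C=C1[O-].[Li+] | intermediate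
3 | (5R,6S)-6-methylcarvone (methyl trans to isopropenyl) | C[C@@H]1C(=O)C(C)=CC[C@H]1C(C)=C | intermediate
4 | propargyl bromide (3-bromoprop-1-yne) | C#CCBr | starting material
5 | lithium enolate of 6-methylcarvone | CC1=CC[C@@H](C(C)=C)C(C)=C1[O-].[Li+] | intermediate
6 | (5S,6S)-2,6-dimethyl-5-(prop-1-en-2-yl)-6-(prop-2-yn-1-yl)cyclohex-2-en-1-one (propargyl trans, methyl cis to isopropenyl) | C#CC[C@]1(C)C(=O)C(C)=CC[C@H]1C(C)=C | intermediate
7 | (E)-alkenyldicyclohexylborane from 6 | C1CCCCC1B(C1CCCCC1)/C=C/C[C@]2(C)C(=O)C(C)=CC[C@H]2C(C)=C | intermediate
8 | 3-[(1S,6S)-1,3-dimethyl-2-oxo-6-(prop-1-en-2-yl)cyclohex-3-en-1-yl]propanal | O=CCC[C@]1(C)C(=O)C(C)=CC[C@H]1C(C)=C | intermediate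
9 | 3β-hydroxy-11-nordrim-7-en-9-one (3-hydroxy-4,4,8,10-tetramethyl-trans-octal-7-en-9-one; 5α-H, 10β-CH3) | O[C@H]1CC[C@]2(C)C(=O)C(C)=CC[C@H]2C1(C)C | intermediate
10 | drima-7,9(11)-dien-3β-ol | O[C@H]1CC[C@]2(C)C(=C)C(C)=CC[C@H]2C1(C)C | intermediate
11 | drima-7,9(11)-dien-3-one | O=C1CC[C@]2(C)C(=C)C(C)=CC[C@H]2C1(C)C | intermediate
12 | drima-7,9(11)-dien-3α-ol | O[C@@H]1CC[C@]2(C)C(=C)C(C)=CC[C@H]2C1(C)C | intermediate
13 | 11-(9-borabicyclo[3.3.1]nonan-9-yl)drim-7-en-3α-ol | O[C@@H]1CC[C@]2(C)[C@@H](CB3C4CCCC3CCC4)C(C)=CC[C@H]2C1(C)C | intermediate
14 | drim-7-ene-3α,11-diol (9α-H) | O[C@@H]1CC[C@]2(C)[C@@H](CO)C(C)=CC[C@H]2C1(C)C | intermediate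
15 | 7α,8α-epoxydrimane-3α,11-diol | O[C@@H]1CC[C@]2(C)[C@@H](CO)[C@]3(C)O[C@@H]3C[C@H]2C1(C)C | intermediate
16 | drimane-3α,8α,11-triol | O[C@@H]1CC[C@]2(C)[C@@H](CO)[C@](C)(O)CC[C@H]2C1(C)C | intermediate
17 | umbelliferone (7-hydroxycoumarin) | O=c1ccc2ccc(O)cc2o1 | starting material
18 | 7-[(3α,8α-dihydroxydriman-11-yl)oxy]coumarin | O[C@@H]1CC[C@]2(C)[C@@H](COc3ccc4ccc(=O)oc4c3)[C@](C)(O)CC[C@H]2C1(C)C | intermediate
19 | angelic acid ((Z)-2-methylbut-2-enoic acid) | C/C=C(/C)C(=O)O | starting material
20 | angelic 2,4,6-trichlorobenzoic anhydride | C/C=C(/C)C(=O)OC(=O)c1c(Cl)cc(Cl)cc1Cl | intermediate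
21 | 3α-angeloyloxy-8α-hydroxy-11-(2-oxo-2H-chromen-7-yloxy)drimane (CNP0189964.4) | C/C=C(/C)C(=O)O[C@@H]1CC[C@]2(C)[C@@H](COc3ccc4ccc(=O)oc4c3)[C@](C)(O)CC[C@H]2C1(C)C | target

**Total step count:** 12.
**Longest linear sequence:** 12 steps (1 → 21).

**Steps most likely to fail**

**Step 4.** The addition of the tertiary C4 radical to the C=O group is reversible. β-Scission of the alkoxy radical followed by plain reduction of the C4 radical (net hydrogenation of the isopropenyl group) may therefore outrun ring closure, as may competing hydrogen-atom transfer to the enone. The fallback replaces the acceptor by one that delivers the C3 ketone directly and does not depend on trapping an alkoxy radical.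
- It sets out from aldehyde 8, which I2 in aqueous NH3/THF should convert into 3-[(1S,6S)-1,3-dimethyl-2-oxo-6-(prop-1-en-2-yl)cyclohex-3-en-1-yl]propanenitrile F1.
- The known iron-hydride cyclisation of alkenyl nitriles (Fe(acac)3, PhSiH3, EtOH, 60 °C) closes the same C3–C4 bond 6-exo-dig to 3-imino-11-nordrim-7-en-9-one F2.
- Dilute aqueous acid hydrolyses this to 11-nordrim-7-ene-3,9-dione F3.
- NaBH4 in MeOH/CH2Cl2 at −78 °C should reduce the saturated C3 ketone ahead of the hindered conjugated C9 ketone by axial attack, which returns to the route at 9.

**Step 10.** Hydride attack at C7 of the 7α,8α-epoxide is an equatorial opening through a twist-boat, against the trans-diaxial rule. Slow conversion, attack at C8 or participation of the C11 alkoxide may intervene. The fallback installs the C8 oxygen by a radical process instead of an SN2 process and bypasses 15.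
- It sets out from 14. Mukaiyama hydration (Mn(dpm)3 cat., PhSiH3, O2, i-PrOH, 0 °C → rt) puts H• on C7.
- The tertiary C8 radical should take up O2 from the α face, away from the axial C10 methyl, to give 8α-hydroperoxydrimane-3α,11-diol F4.
- PPh3 reduces this to triol 16, where the route is rejoined.

**Step 11.** SN2 displacement at C11 is slowed by the branching at C9 between two fully substituted carbons. The 1,3-related C8 hydroxyl may also tie up the phosphonium intermediate or trigger elimination or fragmentation. The fallback forms the O–aryl bond in place of the C11–O bond, so no substitution at C11 is needed.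
- It sets out from 16, which is coupled with commercial 7-bromocoumarin (O=c1ccc2ccc(Br)cc2o1) by palladium-catalysed C–O cross-coupling of a primary alcohol ([Pd(allyl)Cl]2, RockPhos, Cs2CO3, toluene, 90 °C).
- Only the primary alkoxide should bind and reductively eliminate at a useful rate.
- The product is ether 18 itself, where the route is rejoined, so no compound outside the list is made (F0).

**Further compounds**

F1 | step 4 | 3-[(1S,6S)-1,3-dimethyl-2-oxo-6-(prop-1-en-2-yl)cyclohex-3-en-1-yl]propanenitrile | N#CCC[C@]1(C)C(=O)C(C)=CC[C@H]1C(C)=C
F2 | step 4 | 3-imino-11-nordrim-7-en-9-one | N=C1CC[C@]2(C)C(=O)C(C)=CC[C@H]2C1(C)C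
F3 | step 4 | 11-nordrim-7-ene-3,9-dione | O=C1CC[C@]2(C)C(=O)C(C)=CC[C@H]2C1(C)C
F4 | step 10 | 8α-hydroperoxydrimane-3α,11-diol | O[C@@H]1CC[C@]2(C)[C@@H](CO)[C@](C)(OO)CC[C@H]2C1(C)C
F0 | step 11 | none | none
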